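**Retrosynthetic overview**
1. Endgame: the C8 methacrylate, C14 aldehyde, free C15 alcohol, C9 methyl ether (from a C9 ketone) and the 6,12-lactone (C6–OH onto the C12 ester) are all installed on a ten-membered α-silyloxy enone.
2. Enabling feature: the exocyclic methylene C13=C11 of the lactone sits on C7, so C13=C11–C7–C8–C9(–O) is a γ,δ-unsaturated carbonyl (Claisen) retron spanning carbocycle and lactone. Cutting C7–C8 and joining O9 to C13 gives a 12-membered oxacycle (O, C13, C11, C7, C6, C5, C4, C3, C2, C1, C10, C9) with C8 as an exocyclic formyl group.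
3. Key disconnection: a [3,3] shift of the enol silane of that aldehyde contracts 12 → 10. It makes C7–C8, sets C7 and C8 from C6 alone, and releases C9=O and C11=C13.
4. Oxacycle: macro-HWE (C7=C11) after oxa-Michael etherification (O9–C13). The chain comes from (S)-glyceraldehyde acetonide by E-selective Wittig (C4=C5), trans-hydrostannation (C1=C10) and alkenyllithium addition (C9–C10).
5. Ring order: 12-membered oxacycle, then ten-membered carbocycle, then γ-lactone.

Key step: step 16

Remark: germacrane numbering is used (ring C1–C10, C11–C13 acrylate/lactone carbons, C14 on C10, C15 on C4); "ring-cis" means both ring bonds lie on the same side of an alkene; (S)-glyceraldehyde acetonide, (4-methoxybenzyloxy)acetaldehyde and ethyl 2-(diethoxyphosphoryl)acrylate are taken as commercial.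

**Step 1**
Reactants: 1 ethyl (triphenyl-λ5-phosphanylidene)acetate; 2 4-iodobut-1-yne
Product: 4 ethyl 2-(triphenyl-λ5-phosphanylidene)hex-5-ynoate, via phosphonium iodide 3 (not isolated)
Conditions: MeCN, reflux; then aq NaOH, CH2Cl2, 0 °C
Reagents that add atoms: none
Why: C-alkylation of a stabilised phosphorus ylide by a primary iodide, then deprotonation of the salt (ylide alkylation), should give the α-substituted ylide and creates no stereocentre.

**Step 2**
Reactants: 4 ethyl 2-(triphenyl-λ5-phosphanylidene)hex-5-ynoate; 5 (S)-2,2-dimethyl-1,3-dioxolane-4-carbaldehyde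
Product: 6 ethyl (E)-2-(but-3-ynyl)-3-[(4R)-2,2-dimethyl-1,3-dioxolan-4-yl]acrylate
Conditions: CH2Cl2, rt to 40 °C
Reagents that add atoms: none
Why: The Wittig reaction of an α-substituted stabilised ylide is E-selective, so C6 should end trans to the ester carbon C15 and cis to C3 (the later ring-cis C4=C5 alkene), while the C6 stereocentre is carried over unchanged from 5.

**Step 3**
Reactants: 6 ethyl (E)-2-(but-3-ynyl)-3-[(4R)-2,2-dimethyl-1,3-dioxolan-4-yl]acrylate
Product: 7 (E)-allylic alcohol (free C15–OH)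
Conditions: DIBAL-H, CH2Cl2, −78 °C; Rochelle salt
Reagents that add atoms: none
Why: DIBAL-H reduction of an enoate should stop at the allylic alcohol at low temperature and leave the terminal alkyne, the acetonide and the alkene geometry untouched.

**Step 4**
Reactants: 7 (E)-allylic alcohol (free C15–OH)
Product: 8 C15 TBDPS ether
Conditions: TBDPSCl, imidazole, DMF, rt
Reagents that add atoms: tert-butyl(chloro)diphenylsilane CC(C)(C)[Si](Cl)(c1ccccc1)c1ccccc1
Why: Standard silylation of a primary allylic alcohol installs the most robust silyl group, which is removed last.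

**Step 5**
Reactants: 8 C15 TBDPS ether
Product: 9 (2R,3E)-4-(TBDPSO-methyl)oct-3-en-7-yne-1,2-diol (C6/C7 diol)
Conditions: AcOH/H2O 4:1, 40 °C
Reagents that add atoms: none
Why: Acid hydrolysis of the terminal acetonide is placed here because only the acid-stable TBDPS ether is present so far, and C6 is not touched.

**Step 6**
Reactants: 9 C6/C7 diol
Product: 10 C6/C7 bis-TES ether
Conditions: TESCl, imidazole, DMAP (cat.), CH2Cl2, 0 °C to rt
Reagents that add atoms: chlorotriethylsilane CC[Si](Cl)(CC)CC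
Why: Bis-silylation gives a primary/secondary TES pair that the Swern step 12 can later distinguish.

**Step 7**
Reactants: 10 C6/C7 bis-TES ether
Product: 12 propargylic alcohol (C14–OH on C10≡C1), via lithium acetylide 11 (not isolated)
Conditions: n-BuLi, THF, −78 °C; (CH2O)n, −78 °C to rt
Reagents that add atoms: formaldehyde (from paraformaldehyde) C=O
Why: Deprotonation of the terminal alkyne and addition of the acetylide to formaldehyde (hydroxymethylation) brings in C14 together with the free OH needed as directing group in step 8.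

**Step 8**
Reactants: 12 propargylic alcohol
Product: 13 (Z)-alkenylstannane (Bu3Sn on C10)
Conditions: Bu3SnH, [Cp*RuCl]4 (cat.), CH2Cl2, rt
Reagents that add atoms: tributyltin hydride CCCC[SnH](CCCC)CCCC
Why: In the ruthenium-catalysed trans-hydrostannation, hydrogen bonding of the propargylic OH to Ru–Cl steers tin to the proximal carbon C10 and H and Sn add trans, so C2 ends cis to tin and trans to C14, which is the ring-cis geometry of C1=C10.

**Step 9**
Reactants: 13 (Z)-alkenylstannane
Product: 14 C14 TBS ether of the stannane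
Conditions: TBSCl, imidazole, CH2Cl2, 0 °C
Reagents that add atoms: tert-butyl(chloro)dimethylsilane CC(C)(C)[Si](C)(C)Cl
Why: Silylation under nearly neutral conditions protects the only free hydroxyl group without protodestannylation.

**Step 10**
Reactants: 14 C14 TBS ether of the stannane; 15 (4-methoxybenzyloxy)acetaldehyde
Product: 17 allylic alcohol (C9–OH and C8H2OPMB; both C9 epimers), via alkenyllithium 16 (not isolated)
Conditions: n-BuLi, THF, −78 °C; then 15, −78 °C
Reagents that add atoms: none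
Why: Tin–lithium exchange keeps the alkene geometry and 1,2-addition to the aldehyde forms C9–C10; the C9 carbinol may form as an epimer mixture because C9 becomes sp2 in step 16.

**Step 11**
Reactants: 17 allylic alcohol (C9 epimers); 18 ethyl 2-(diethoxyphosphoryl)acrylate
Product: 19 ether phosphonate (O9–C13H2–C11H(CO2Et)P(O)(OEt)2)
Conditions: KHMDS, THF, −78 °C; 18, −78 to −20 °C; AcOH
Reagents that add atoms: none
Why: Oxa-Michael addition of the potassium alkoxide to the doubly activated acrylate is driven by formation of the stabilised phosphonoacetate anion, which is protonated on quench, and the new C11 centre is erased in step 13.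

**Step 12**
Reactants: 19 ether phosphonate
Product: 20 C7 aldehyde (C6–OTES retained)
Conditions: (COCl)2, DMSO, CH2Cl2, −78 to −30 °C; Et3N
Reagents that add atoms: none
Why: Under Swern conditions a primary TES ether is cleaved and oxidised in situ much faster than a secondary TES, primary TBS or TBDPS ether (selective oxidative desilylation), and A(1,3) strain keeps the C6–H bond in the alkene plane, which protects C6 from epimerisation.

**Step 13**
Reactants: 20 C7 aldehyde
Product: 21 12-membered oxacycle with CH2OPMB on C9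
Conditions: LiCl, DBU, MeCN, 1 mM (slow addition), rt
Reagents that add atoms: none
Why: The intramolecular Horner–Wadsworth–Emmons olefination under Masamune–Roush conditions at high dilution closes the 12-membered ring and, as is usual for α-substituted phosphonoacetates, should place the ester trans to C6 so that C6 and C13 are ring-cis.

**Step 14**
Reactants: 21 12-membered oxacycle with CH2OPMB on C9
Product: 22 oxacycle carbinol (C8H2OH on C9)
Conditions: DDQ, CH2Cl2/pH 7 buffer, 0 °C
Reagents that add atoms: none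
Why: Oxidative cleavage of the PMB ether by DDQ attacks only the electron-rich arene and should spare the silyl ethers, the enoate and the trisubstituted alkenes.

**Step 15**
Reactants: 22 oxacycle carbinol
Product: 23 oxacycle carbaldehyde (C8HO on C9)
Conditions: Dess–Martin periodinane, NaHCO3, CH2Cl2, 0 °C
Reagents that add atoms: none
Why: The buffered Dess–Martin oxidation is neutral and fast, which matters because this α-alkoxy β,γ-unsaturated aldehyde would slip into conjugation under base, so it is used at once.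

**Step 16**
Reactants: 23 oxacycle carbaldehyde
Product: 25 ten-membered α-silyloxy enone (6R,7S,8S), via (Z)-enol silane 24 (not isolated)
Conditions: TBSOTf, Et3N, CH2Cl2, −78 to 0 °C; pentane filtration; then PhMe (dilute), 80 °C
Reagents that add atoms: tert-butyldimethylsilyl triflate CC(C)(C)[Si](C)(C)OS(=O)(=O)C(F)(F)F
Why: Proposed new method: soft enolisation of the formyl group (both C9 epimers converge) should give the (Z)-enol silane 24, in which the exocyclic carbon C8 and the ring atoms C9–O–C13–C11=C7 form an allyl vinyl ether that undergoes a concerted, strongly polarised [3,3] shift (donor OSi on C8, acceptor CO2Et on C11), so that C8–C7 forms, O–C13 breaks, C9 becomes the ketone and C13 the exocyclic methylene. The closest known reaction types are the Claisen rearrangement of enols, enolates and enol silanes of α-allyloxy carbonyl compounds and the Ireland–Claisen ring contraction of macrolactones; what is new is the offset topology with one exocyclic terminus, by which O, C13 and C11 leave the ring, C8 enters it and the 12-membered oxacycle contracts by two atoms. The ten-membered carbocycle closes transannularly through a six-centre chair array bridged by the chain C10–C1–C2–C3–C4–C5–C6, and no other ring is formed. C7 is controlled by C6: A(1,3) strain with C13H2 holds H6 in the alkene plane and the short tether forces C5 onto the face that C8 attacks, so the C6–OTES bond stands anti to the new bond, which gives the O6/C11 syn relation of the later trans-lactone. C8 is controlled by the two alkene geometries: with the ring-cis C7=C11 alkene (C6 axial) and the Z enol silane (OSi axial) the chair gives the C11/O8 anti pair. The step needs three selectivities: Z-selective silylation (OSi avoids the branched alkenyl carbon C10), chair over boat (in the boat C10 would sit over the ester), and the [3,3] shift ahead of a [1,5]-hydrogen shift or a Diels–Alder reaction of the diene (push–pull substitution lowers the Claisen barrier, and the Z-substituted diene terminus disfavours the s-cis form).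

**Step 17**
Reactants: 25 ten-membered α-silyloxy enone
Product: 26 (9S)-allylic alcohol
Conditions: NaBH4, CeCl3·7H2O, MeOH/THF, −78 °C
Reagents that add atoms: none
Why: In the Luche 1,2-reduction the Felkin–Anh arrangement places the C8–OTBS bond perpendicular to the carbonyl group, and hydride comes anti to it from the ring periphery, which should give the 8,9-syn (9S) alcohol while the acrylate and the silyl ethers survive at −78 °C.

**Step 18**
Reactants: 26 (9S)-allylic alcohol
Product: 27 C9 methyl ether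
Conditions: Me3OBF4, 1,8-bis(dimethylamino)naphthalene, 4 Å MS, CH2Cl2, rt
Reagents that add atoms: trimethyloxonium tetrafluoroborate C[O+](C)C.F[B-](F)(F)F
Why: O-methylation with the Meerwein salt and a non-nucleophilic base avoids an alkoxide, and thereby silyl migration from O8 or lactonisation onto C12, with retention at C9.

**Step 19**
Reactants: 27 C9 methyl ether
Product: 29 trans-6,12-lactone with free C14–OH, via dihydroxy ester 28 (not isolated)
Conditions: CSA (cat.), MeOH/CH2Cl2, 0 °C to rt; then CSA (cat.), CH2Cl2, rt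
Reagents that add atoms: none
Why: Acid-catalysed methanolysis removes the labile secondary TES and primary allylic TBS ethers but not the hindered secondary TBS or the TBDPS ether, and the freed C6–OH closes the γ-lactone onto C12 (lactonisation) with the trans fusion already fixed by C6 and C7.

**Step 20**
Reactants: 29 trans-6,12-lactone with free C14–OH
Product: 30 C14 enal
Conditions: MnO2, CH2Cl2, rt
Reagents that add atoms: none
Why: MnO2 oxidises only allylic alcohols and the C14 carbinol is the only one left, so the enal should form without change of the C1=C10 geometry.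

**Step 21**
Reactants: 30 C14 enal
Product: 31 C8 alcohol
Conditions: HF·pyridine, pyridine, THF, 0 °C to rt
Reagents that add atoms: none
Why: Buffered HF·pyridine cleaves the secondary TBS ether faster than the primary TBDPS ether and is compatible with the enal and the α-methylene lactone.

**Step 22**
Reactants: 31 C8 alcohol
Product: 32 C8 methacrylate (15-O-TBDPS)
Conditions: methacrylic anhydride, Et3N, DMAP (cat.), CH2Cl2, 0 °C to rt
Reagents that add atoms: methacrylic anhydride C=C(C)C(=O)OC(=O)C(C)=C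
Why: DMAP-catalysed acylation of the only free hydroxyl group installs the ester with retention at C8.

**Step 23**
Reactants: 32 C8 methacrylate (15-O-TBDPS)
Product: 33 target CNP0114830.1
Conditions: HF·pyridine (large excess), MeCN, rt
Reagents that add atoms: none
Why: Acidic fluoride removes the last silyl group without the basic conditions that would add to the three Michael acceptors or shift the ester.

**Compound list**
1 | ethyl (triphenyl-λ5-phosphanylidene)acetate | CCOC(=O)C=P(c1ccccc1)(c1ccccc1)c1ccccc1 | starting material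
2 | 4-iodobut-1-yne | C#CCCI | starting material
3 | (1-ethoxy-1-oxohex-5-yn-2-yl)triphenylphosphonium iodide (not isolated) | CCOC(=O)C(CCC#C)[P+](c1ccccc1)(c1ccccc1)c1ccccc1.[I-] | intermediate
4 | ethyl 2-(triphenyl-λ5-phosphanylidene)hex-5-ynoate | CCOC(=O)C(CCC#C)=P(c1ccccc1)(c1ccccc1)c1ccccc1 | intermediate
5 | (S)-2,2-dimethyl-1,3-dioxolane-4-carbaldehyde | CC1(C)OC[C@@H](C=O)O1 | starting material
6 | ethyl (E)-2-(but-3-ynyl)-3-[(4R)-2,2-dimethyl-1,3-dioxolan-4-yl]acrylate | CC1(C)OC[C@@H](/C=C(/C(=O)OCC)CCC#C)O1 | intermediate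
7 | (E)-2-(but-3-ynyl)-3-[(4R)-2,2-dimethyl-1,3-dioxolan-4-yl]prop-2-en-1-ol | CC1(C)OC[C@@H](/C=C(/CO)CCC#C)O1 | intermediate
8 | TBDPS ether of 7 | CC1(C)OC[C@@H](/C=C(/CO[Si](c2ccccc2)(c2ccccc2)C(C)(C)C)CCC#C)O1 | intermediate
9 | (2R,3E)-4-(TBDPSO-methyl)oct-3-en-7-yne-1,2-diol | OC[C@H](O)/C=C(/CO[Si](c1ccccc1)(c1ccccc1)C(C)(C)C)CCC#C | intermediate
10 | 1,2-bis-TES ether of 9 (6R) | CC[Si](CC)(CC)OC[C@H](O[Si](CC)(CC)CC)/C=C(/CO[Si](c1ccccc1)(c1ccccc1)C(C)(C)C)CCC#C | intermediate
11 | lithium acetylide of 10 (not isolated) | CC[Si](CC)(CC)OC[C@H](O[Si](CC)(CC)CC)/C=C(/CO[Si](c1ccccc1)(c1ccccc1)C(C)(C)C)CCC#C[Li] | intermediate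
12 | (6E,8R)-6-(TBDPSO-methyl)-8,9-bis(TESO)non-6-en-2-yn-1-ol | CC[Si](CC)(CC)OC[C@H](O[Si](CC)(CC)CC)/C=C(/CO[Si](c1ccccc1)(c1ccccc1)C(C)(C)C)CCC#CCO | intermediate
13 | (2Z,6E,8R)-2-(tributylstannyl)nona-2,6-dien-1-ol derived from 12 (Sn on C10, cis to C2) | CC[Si](CC)(CC)OC[C@H](O[Si](CC)(CC)CC)/C=C(/CO[Si](c1ccccc1)(c1ccccc1)C(C)(C)C)CC/C=C(/CO)[Sn](CCCC)(CCCC)CCCC | intermediate
14 | C14 TBS ether of 13 | CC[Si](CC)(CC)OC[C@H](O[Si](CC)(CC)CC)/C=C(/CO[Si](c1ccccc1)(c1ccccc1)C(C)(C)C)CC/C=C(/CO[Si](C)(C)C(C)(C)C)[Sn](CCCC)(CCCC)CCCC | intermediate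
15 | (4-methoxybenzyloxy)acetaldehyde | O=CCOCc1ccc(OC)cc1 | starting material
16 | alkenyllithium from 14 (Li on C10, geometry retained; not isolated) | CC[Si](CC)(CC)OC[C@H](O[Si](CC)(CC)CC)/C=C(/CO[Si](c1ccccc1)(c1ccccc1)C(C)(C)C)CC/C=C(/CO[Si](C)(C)C(C)(C)C)[Li] | intermediate
17 | open-chain allylic alcohol: C9H(OH)–C8H2OPMB on C10; C2 cis to C9; 6R; both C9 epimers | CC[Si](CC)(CC)OC[C@H](O[Si](CC)(CC)CC)/C=C(/CO[Si](c1ccccc1)(c1ccccc1)C(C)(C)C)CC/C=C(/CO[Si](C)(C)C(C)(C)C)C(O)COCc1ccc(OC)cc1 | intermediate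
18 | ethyl 2-(diethoxyphosphoryl)acrylate | C=C(C(=O)OCC)P(=O)(OCC)OCC | starting material
19 | ether phosphonate: O9–C13H2–C11H(CO2Et)P(O)(OEt)2; 6R; C9 and C11 epimers | CC[Si](CC)(CC)OC[C@H](O[Si](CC)(CC)CC)/C=C(/CO[Si](c1ccccc1)(c1ccccc1)C(C)(C)C)CC/C=C(/CO[Si](C)(C)C(C)(C)C)C(COCc1ccc(OC)cc1)OCC(C(=O)OCC)P(=O)(OCC)OCC | intermediate
20 | C7 aldehyde of 19 (6R, α-OTES) | O=C[C@H](O[Si](CC)(CC)CC)/C=C(/CO[Si](c1ccccc1)(c1ccccc1)C(C)(C)C)CC/C=C(/CO[Si](C)(C)C(C)(C)C)C(COCc1ccc(OC)cc1)OCC(C(=O)OCC)P(=O)(OCC)OCC | intermediate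
21 | 12-membered oxacycle: ring O–C13H2–C11(CO2Et)=C7H–C6H(OTES)–C5H=C4(CH2OTBDPS)–C3H2–C2H2–C1H=C10(CH2OTBS)–C9H(CH2OPMB); 6R; all three ring alkenes ring-cis; C9 epimers | COc1ccc(COCC2OC/C(C(=O)OCC)=C\[C@H](O[Si](CC)(CC)CC)/C=C(/CO[Si](c3ccccc3)(c3ccccc3)C(C)(C)C)CC/C=C2/CO[Si](C)(C)C(C)(C)C)cc1 | intermediate
22 | oxacycle as 21 with CH2OH on C9 | OCC1OC/C(C(=O)OCC)=C\[C@H](O[Si](CC)(CC)CC)/C=C(/CO[Si](c2ccccc2)(c2ccccc2)C(C)(C)C)CC/C=C1/CO[Si](C)(C)C(C)(C)C | intermediate
23 | oxacycle as 21 with CHO (C8) on C9 | O=CC1OC/C(C(=O)OCC)=C\[C@H](O[Si](CC)(CC)CC)/C=C(/CO[Si](c2ccccc2)(c2ccccc2)C(C)(C)C)CC/C=C1/CO[Si](C)(C)C(C)(C)C | intermediate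
24 | (Z)-enol silane of 23: exocyclic C8H(OTBS)=C9, O8 cis to O9 (not isolated) | CC(C)(C)[Si](C)(C)O/C=C1\OC/C(C(=O)OCC)=C\[C@H](O[Si](CC)(CC)CC)/C=C(/CO[Si](c2ccccc2)(c2ccccc2)C(C)(C)C)CC/C=C1/CO[Si](C)(C)C(C)(C)C | intermediate
25 | ten-membered enone: C9=O, 8S-OTBS, 7S-C(=CH2)CO2Et, 6R-OTES, ring-cis C4=C5 (CH2OTBDPS) and C1=C10 (CH2OTBS) | CC(C)(C)[Si](C)(C)O[C@H]1[C@@H](C(=C)C(=O)OCC)[C@H](O[Si](CC)(CC)CC)/C=C(/CO[Si](c2ccccc2)(c2ccccc2)C(C)(C)C)CC/C=C(/CO[Si](C)(C)C(C)(C)C)C1=O | intermediate
26 | (6R,7S,8S,9S)-allylic alcohol from 25 | CC(C)(C)[Si](C)(C)O[C@H]1[C@@H](C(=C)C(=O)OCC)[C@H](O[Si](CC)(CC)CC)/C=C(/CO[Si](c2ccccc2)(c2ccccc2)C(C)(C)C)CC/C=C(/CO[Si](C)(C)C(C)(C)C)[C@@H]1O | intermediate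
27 | C9 methyl ether of 26 | CC(C)(C)[Si](C)(C)O[C@H]1[C@@H](C(=C)C(=O)OCC)[C@H](O[Si](CC)(CC)CC)/C=C(/CO[Si](c2ccccc2)(c2ccccc2)C(C)(C)C)CC/C=C(/CO[Si](C)(C)C(C)(C)C)[C@@H]1OC | intermediate
28 | dihydroxy ester (free C6–OH and C14–OH; not isolated) | CC(C)(C)[Si](C)(C)O[C@H]1[C@@H](C(=C)C(=O)OCC)[C@H](O)/C=C(/CO[Si](c2ccccc2)(c2ccccc2)C(C)(C)C)CC/C=C(/CO)[C@@H]1OC | intermediate
29 | trans-6,12-lactone, 8-OTBS, 9-OMe, 15-OTBDPS, free C14–OH | CC(C)(C)[Si](C)(C)O[C@H]1[C@H]2C(=C)C(=O)O[C@@H]2/C=C(/CO[Si](c3ccccc3)(c3ccccc3)C(C)(C)C)CC/C=C(/CO)[C@@H]1OC | intermediate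
30 | C14 enal of 29 | CC(C)(C)[Si](C)(C)O[C@H]1[C@H]2C(=C)C(=O)O[C@@H]2/C=C(/CO[Si](c3ccccc3)(c3ccccc3)C(C)(C)C)CC/C=C(/C=O)[C@@H]1OC | intermediate
31 | C8 alcohol (15-OTBDPS) | O[C@H]1[C@H]2C(=C)C(=O)O[C@@H]2/C=C(/CO[Si](c3ccccc3)(c3ccccc3)C(C)(C)C)CC/C=C(/C=O)[C@@H]1OC | intermediate
32 | C8 methacrylate (15-OTBDPS) | C=C(C)C(=O)O[C@H]1[C@H]2C(=C)C(=O)O[C@@H]2/C=C(/CO[Si](c3ccccc3)(c3ccccc3)C(C)(C)C)CC/C=C(/C=O)[C@@H]1OC | intermediate
33 | CNP0114830.1, (6R,7S,8S,9S) | C=C(C)C(=O)O[C@H]1[C@H]2C(=C)C(=O)O[C@@H]2/C=C(/CO)CC/C=C(/C=O)[C@@H]1OC | target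

**Totals and risks**

Total step count: 23. Longest linear sequence: 23 steps (from 1 and 2).

**Steps most likely to fail**

1. Step 16 (labelled step).
- What may go wrong: the transannular chair may be too strained. The enol silane could then be consumed by desilylation, by E/Z leakage with loss of control at C8, or by a [1,5]-hydrogen shift before C7–C8 forms.
- Fallback with known chemistry: intramolecular Barbier allylation of an aldehyde by a 2-(bromomethyl)acrylate, an established closure of ten-membered germacranolide rings. It sets out from 17 and comes back at 27.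
- The C9 epimers of 17 are separated. The (9S)-alcohol F1 is methylated (Me3OBF4, 1,8-bis(dimethylamino)naphthalene) to the methyl ether F2, and the selective Swern oxidation used in step 12 gives the C7 aldehyde F3.
- A Morita–Baylis–Hillman reaction with ethyl acrylate (DABCO) gives the hydroxy acrylate F4, which NBS/Me2S converts with allylic transposition into the (Z)-allylic bromide F5.
- DDQ frees the primary alcohol F6 and Dess–Martin periodinane gives the C8 aldehyde F7.
- Indium powder in THF/H2O at high dilution closes C7–C8 through the cyclic six-centre allylindium transition state (syn adduct) to the ten-membered homoallylic alcohol F8. TBSOTf/2,6-lutidine then gives 27.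

2. Step 13.
- What may go wrong: oligomerisation may outrun cyclisation, the phosphonate anion may lose the alkoxide by E1cB, or the α-silyloxy aldehyde may epimerise under base.
- The fallback replaces both the etherification and the olefination by ring-closing metathesis. It sets out from 17 and comes back at 21.
- O-alkylation of 17 with ethyl 2-(bromomethyl)acrylate (NaH, THF, 0 °C) gives the acrylate ether F9. The selective Swern oxidation gives the aldehyde F10, and methylenation (Ph3P=CH2) gives the terminal alkene F11.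
- A second-generation ruthenium alkylidene catalyst (toluene, 80 °C, high dilution) joins the vinyl group and the 1,1-disubstituted acrylate to give 21. The trisubstituted alkenes stay spectators.

3. Step 17.
- What may go wrong: the ring conformation rather than the Felkin–Anh preference may decide which carbonyl face is open, giving poor facial selectivity, and the silyl group may migrate from O8 to O9.
- The fallback changes from substrate to reagent control. It sets out from 25 and comes back at 26.
- The enone is reduced with (S)-Me-CBS oxazaborolidine and catecholborane (toluene, −78 °C). With the α-branched alkenyl residue C10 as the large group, this antipode should deliver hydride to the face that leads to 9S. No new compound arises (F0).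

**Further compounds**
F1 | step 16 | (9S)-epimer of 17 | CC[Si](CC)(CC)OC[C@H](O[Si](CC)(CC)CC)/C=C(/CO[Si](c1ccccc1)(c1ccccc1)C(C)(C)C)CC/C=C(/CO[Si](C)(C)C(C)(C)C)[C@H](O)COCc1ccc(OC)cc1
F2 | step 16 | (9S)-methyl ether of F1 | CC[Si](CC)(CC)OC[C@H](O[Si](CC)(CC)CC)/C=C(/CO[Si](c1ccccc1)(c1ccccc1)C(C)(C)C)CC/C=C(/CO[Si](C)(C)C(C)(C)C)[C@H](OC)COCc1ccc(OC)cc1
F3 | step 16 | C7 aldehyde from F2 | O=C[C@H](O[Si](CC)(CC)CC)/C=C(/CO[Si](c1ccccc1)(c1ccccc1)C(C)(C)C)CC/C=C(/CO[Si](C)(C)C(C)(C)C)[C@H](OC)COCc1ccc(OC)cc1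
F4 | step 16 | Morita–Baylis–Hillman adduct (C7 carbinol epimers) | C=C(C(=O)OCC)C(O)[C@H](O[Si](CC)(CC)CC)/C=C(/CO[Si](c1ccccc1)(c1ccccc1)C(C)(C)C)CC/C=C(/CO[Si](C)(C)C(C)(C)C)[C@H](OC)COCc1ccc(OC)cc1
F5 | step 16 | (Z)-2-(bromomethyl)enoate (C13–Br, C13 cis to C6) | BrC/C(C(=O)OCC)=C\[C@H](O[Si](CC)(CC)CC)/C=C(/CO[Si](c1ccccc1)(c1ccccc1)C(C)(C)C)CC/C=C(/CO[Si](C)(C)C(C)(C)C)[C@H](OC)COCc1ccc(OC)cc1
F6 | step 16 | primary C8 alcohol from F5 | BrC/C(C(=O)OCC)=C\[C@H](O[Si](CC)(CC)CC)/C=C(/CO[Si](c1ccccc1)(c1ccccc1)C(C)(C)C)CC/C=C(/CO[Si](C)(C)C(C)(C)C)[C@H](OC)CO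
F7 | step 16 | C8 aldehyde from F6 | BrC/C(C(=O)OCC)=C\[C@H](O[Si](CC)(CC)CC)/C=C(/CO[Si](c1ccccc1)(c1ccccc1)C(C)(C)C)CC/C=C(/CO[Si](C)(C)C(C)(C)C)[C@H](OC)C=O
F8 | step 16 | ten-membered (6R,7R,8S,9S)-homoallylic alcohol (free C8–OH) | O[C@H]1[C@@H](C(=C)C(=O)OCC)[C@H](O[Si](CC)(CC)CC)/C=C(/CO[Si](c2ccccc2)(c2ccccc2)C(C)(C)C)CC/C=C(/CO[Si](C)(C)C(C)(C)C)[C@@H]1OC
F9 | step 13 | O9 2-(ethoxycarbonyl)allyl ether of 17 | CC[Si](CC)(CC)OC[C@H](O[Si](CC)(CC)CC)/C=C(/CO[Si](c1ccccc1)(c1ccccc1)C(C)(C)C)CC/C=C(/CO[Si](C)(C)C(C)(C)C)C(COCc1ccc(OC)cc1)OCC(=C)C(=O)OCC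
F10 | step 13 | C7 aldehyde from F9 | O=C[C@H](O[Si](CC)(CC)CC)/C=C(/CO[Si](c1ccccc1)(c1ccccc1)C(C)(C)C)CC/C=C(/CO[Si](C)(C)C(C)(C)C)C(COCc1ccc(OC)cc1)OCC(=C)C(=O)OCC
F11 | step 13 | terminal C7 vinyl compound from F10 | C=C[C@H](O[Si](CC)(CC)CC)/C=C(/CO[Si](c1ccccc1)(c1ccccc1)C(C)(C)C)CC/C=C(/CO[Si](C)(C)C(C)(C)C)C(COCc1ccc(OC)cc1)OCC(=C)C(=O)OCC
F0 | step 17 | none | none
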